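**Retrosynthetic overview**
1. Agastenol 15 ⇐ desilylation, then Mitsunobu ester C–O bond between primary alcohol 12 and 4-hydroxybenzoic acid 13.
2. 12 ⇐ CO2H reduction of acid 11 ⇐ removal of the C5 lactone carbonyl from arylidene-lactone acid 9.
3. 9 ⇐ base-induced β-elimination opening one lactone of C2-symmetric bislactone 8 (creates the E-benzylidene, frees the C3 carboxyl; the two rings are equivalent).
4. 8 ⇐ succinyl bis(oxazolidinone) 5 + two molecules of aldehyde 2: double boron syn-aldol, then double lactonization with loss of both auxiliaries (two C–C bonds, four stereocentres, both rings in one operation).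
5. Ring order: both γ-lactone rings close together (step 3); one is sacrificed (step 4), the other is deoxygenated to the tetrahydrofuran (step 5); the three arene rings are bought (vanillin, 4-hydroxybenzoic acid).

Assumption: the target is taken exactly as drawn in the SMILES, i.e. (2R,3S), 2-aryl and 3-CH2O trans, E-alkene with the aryl cis to C3.

Ar = 3-methoxy-4-(triisopropylsilyloxy)phenyl throughout.

**Step 1**
Reactants: 1 vanillin
Product: 2 3-methoxy-4-(triisopropylsilyloxy)benzaldehyde
Conditions: TIPSCl, imidazole, DMF, rt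
Reagents that add atoms: triisopropylsilyl chloride (TIPSCl), CC(C)[Si](Cl)(C(C)C)C(C)C
Why: Standard imidazole-promoted silylation of the phenol; the bulky silyl ether blocks quinone-methide chemistry and tolerates the later base, hydride and BF3 steps; no stereocentre is involved.

**Step 2**
Reactants: 3 succinyl chloride; 4 (R)-4-benzyl-1,3-oxazolidin-2-one (2 equiv)
Product: 5 (4R,4'R)-3,3'-(butanedioyl)bis(4-benzyl-1,3-oxazolidin-2-one)
Conditions: 4, n-BuLi, THF, −78 °C; then 3, −78 to 0 °C
Reagents that add atoms: none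
Why: Twofold N-acylation of the lithiated oxazolidinone by the diacid chloride (standard Evans imide formation); the (R)-auxiliary is chosen because it leads to the (2R,3S) series of the target, and no new stereocentre is formed.

**Step 3**
Reactants: 5; 2 (2.5 equiv)
Product: 8 (1R,2R,5R,6R)-2,6-di(Ar)-3,7-dioxabicyclo[3.3.0]octane-4,8-dione, via bis(dibutylboron) dienolate 6 (not isolated), via bis-aldol diol 7 (not isolated)
Conditions: Bu2BOTf (2.4 equiv), i-Pr2NEt (3 equiv), CH2Cl2, −78 to 0 °C; 2, −78 to 0 °C; pH 7 buffer, MeOH, H2O2, 0 °C; then PPTS (cat.), PhMe, 60 °C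
Reagents that add atoms: none
Why: Proposed new method: double soft enolization gives the (Z,Z)-bis(boron enolate) 6, each Z-enolate adds to 2 through a Zimmerman–Traxler chair on the face opposite the benzyl group of its own (R)-auxiliary (Evans syn-aldol), so both α-carbons and both carbinol carbons become R (syn), and each freed hydroxyl then attacks the distal imide carbonyl 5-exo-trig, expelling the auxiliary and closing the two cis-fused lactone rings with exo aryl groups; the closest known reactions are the Evans boron aldol–lactonization of succinate half-ester imides and the racemic TiCl4 double aldol–bislactonization of 2,5-bis(trimethylsilyloxy)furan with aldehydes.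

**Step 4**
Reactants: 8
Product: 9 (2R,3R,4E)-2-(Ar)-4-[(Ar)methylidene]-5-oxooxolane-3-carboxylic acid
Conditions: DBU (1.2 equiv), CH2Cl2, 0 °C to rt; aq. citric acid
Reagents that add atoms: none
Why: E1cB β-elimination: deprotonation α to one lactone carbonyl expels the β-acyloxy (carboxylate) group of the other ring, an isomerization that gives the conjugated, thermodynamically preferred E-arylidene lactone (aryl anti to C=O); the carboxylate formed protects C3–H and the remaining ring from a second elimination, C2 and C3 are untouched, and either ring of C2-symmetric 8 gives the same product.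

**Step 5**
Reactants: 9
Product: 11 (2R,3R,4E)-2-(Ar)-4-[(Ar)methylidene]oxolane-3-carboxylic acid, via lactol 10 (not isolated)
Conditions: i-Bu2AlH (2.3 equiv), CH2Cl2, −78 °C; then Et3SiH, BF3·OEt2, −78 to −30 °C
Reagents that add atoms: none
Why: Lactone-to-cyclic-ether deoxygenation (lactol formation, then ionic hydrogenation): i-Bu2AlH first masks the acid as its aluminium carboxylate and adds once (1,2) to the lactone, BF3 ionizes lactolate 10 to the styrene-conjugated oxocarbenium ion and Et3SiH delivers hydride at C5; no stereocentre is formed or touched, and any carboxylate-trapped acylal can only re-ionize to the same cation.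

**Step 6**
Reactants: 11
Product: 12 [(2R,3S,4E)-2-(Ar)-4-[(Ar)methylidene]oxolan-3-yl]methanol
Conditions: LiAlH4, THF, 0 °C
Reagents that add atoms: none
Why: Hydride reduction of the carboxylic acid to the primary alcohol; the isolated styrene, the benzylic ether and the aryl silyl ethers are inert at 0 °C, and C3 keeps its configuration (R becomes S only through the priority change).

**Step 7**
Reactants: 12; 13 4-hydroxybenzoic acid
Product: 14 [(2R,3S,4E)-2-(Ar)-4-[(Ar)methylidene]oxolan-3-yl]methyl 4-hydroxybenzoate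
Conditions: PPh3, DIAD, THF, 0 °C to rt
Reagents that add atoms: none
Why: Mitsunobu esterification: the alkoxyphosphonium of the primary alcohol is displaced by the carboxylate (pKa about 4.5) much faster than by the phenol (pKa about 9), so 13 is used unprotected; reaction occurs at the CH2 and no stereocentre is involved.

**Step 8**
Reactants: 14
Product: 15 agastenol
Conditions: Bu4NF, AcOH (1:1), THF, 0 °C
Reagents that add atoms: none
Why: Fluoride cleavage of the two aryl silyl ethers; the acetic acid buffer keeps the phenols protonated, so the 2-aryl ether does not open through a quinone methide and the ester does not migrate; stereocentres and alkene geometry are untouched.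

**Compound list**
1 | vanillin (4-hydroxy-3-methoxybenzaldehyde) | COc1cc(C=O)ccc1O | starting material
2 | 3-methoxy-4-(triisopropylsilyloxy)benzaldehyde | COc1cc(C=O)ccc1O[Si](C(C)C)(C(C)C)C(C)C | intermediate
3 | succinyl chloride | O=C(Cl)CCC(=O)Cl | starting material
4 | (R)-4-benzyl-1,3-oxazolidin-2-one | O=C1N[C@H](Cc2ccccc2)CO1 | starting material
5 | (4R,4'R)-3,3'-(butanedioyl)bis(4-benzyl-1,3-oxazolidin-2-one) | O=C(CCC(=O)N1C(=O)OC[C@H]1Cc1ccccc1)N1C(=O)OC[C@H]1Cc1ccccc1 | intermediate
6 | (Z,Z)-bis(dibutylboron) dienolate of 5, not isolated | CCCCB(CCCC)O/C(=C\C=C(/OB(CCCC)CCCC)N1C(=O)OC[C@H]1Cc1ccccc1)N1C(=O)OC[C@H]1Cc1ccccc1 | intermediate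
7 | bis-aldol diol: (2R,3R)-2,3-bis[(R)-hydroxy(Ar)methyl]succinyl bis-imide of 4, not isolated | O=C(N1C(=O)OC[C@H]1Cc1ccccc1)[C@@H]([C@@H](O)c1ccc(O[Si](C(C)C)(C(C)C)C(C)C)c(OC)c1)[C@@H](C(=O)N1C(=O)OC[C@H]1Cc1ccccc1)[C@@H](O)c1ccc(O[Si](C(C)C)(C(C)C)C(C)C)c(OC)c1 | intermediate
8 | (1R,2R,5R,6R)-2,6-di(Ar)-3,7-dioxabicyclo[3.3.0]octane-4,8-dione; cis-fused, both aryl groups exo | O=C1[C@H]2[C@H](c3ccc(O[Si](C(C)C)(C(C)C)C(C)C)c(OC)c3)OC(=O)[C@H]2[C@H](c2ccc(O[Si](C(C)C)(C(C)C)C(C)C)c(OC)c2)O1 | intermediate
9 | (2R,3R,4E)-2-(Ar)-4-[(Ar)methylidene]-5-oxooxolane-3-carboxylic acid; 2,3-trans | OC(=O)[C@H]1[C@H](c2ccc(O[Si](C(C)C)(C(C)C)C(C)C)c(OC)c2)OC(=O)/C1=C/c1ccc(O[Si](C(C)C)(C(C)C)C(C)C)c(OC)c1 | intermediate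
10 | (2R,3R,4E)-5-hydroxy-2-(Ar)-4-[(Ar)methylidene]oxolane-3-carboxylic acid; lactol, both C5 anomers, present as its aluminium lactolate, not isolated | OC(=O)[C@H]1[C@H](c2ccc(O[Si](C(C)C)(C(C)C)C(C)C)c(OC)c2)OC(O)/C1=C/c1ccc(O[Si](C(C)C)(C(C)C)C(C)C)c(OC)c1 | intermediate
11 | (2R,3R,4E)-2-(Ar)-4-[(Ar)methylidene]oxolane-3-carboxylic acid | OC(=O)[C@H]1[C@H](c2ccc(O[Si](C(C)C)(C(C)C)C(C)C)c(OC)c2)OC/C1=C/c1ccc(O[Si](C(C)C)(C(C)C)C(C)C)c(OC)c1 | intermediate
12 | [(2R,3S,4E)-2-(Ar)-4-[(Ar)methylidene]oxolan-3-yl]methanol | OC[C@H]1[C@H](c2ccc(O[Si](C(C)C)(C(C)C)C(C)C)c(OC)c2)OC/C1=C/c1ccc(O[Si](C(C)C)(C(C)C)C(C)C)c(OC)c1 | intermediate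
13 | 4-hydroxybenzoic acid | OC(=O)c1ccc(O)cc1 | starting material
14 | bis(triisopropylsilyl) agastenol: [(2R,3S,4E)-2-(Ar)-4-[(Ar)methylidene]oxolan-3-yl]methyl 4-hydroxybenzoate | O=C(OC[C@H]1[C@H](c2ccc(O[Si](C(C)C)(C(C)C)C(C)C)c(OC)c2)OC/C1=C/c1ccc(O[Si](C(C)C)(C(C)C)C(C)C)c(OC)c1)c1ccc(O)cc1 | intermediate
15 | agastenol: [(2R,3S,4E)-2-(4-hydroxy-3-methoxyphenyl)-4-[(4-hydroxy-3-methoxyphenyl)methylidene]oxolan-3-yl]methyl 4-hydroxybenzoate | COc1cc(/C=C2/CO[C@@H](c3ccc(O)c(OC)c3)[C@@H]2COC(=O)c2ccc(O)cc2)ccc1O | target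

**Step count and risks**
Total steps: 8. Longest linear sequence: 7 (steps 1, 3, 4, 5, 6, 7, 8 from vanillin; equally steps 2 to 8 from succinyl chloride).

Most likely to fail:

Step 3 (double aldol–bislactonization). Risks are incomplete second enolization, a mismatched second aldol, or one lactone closing before the second aldol. The fallback sets out from 2 and comes back at 9, giving up absolute control at the ring-forming stage. Aldehyde 2 (2 equiv) and commercial 2,5-bis(trimethylsilyloxy)furan with TiCl4 in CH2Cl2 at −78 °C, then acid lactonization, give the same cis-fused exo,exo-bislactone as a racemate. This is 8 together with the enantiomeric (1S,2S,5S,6S)-bislactone F1. DBU as in step 4 gives the racemic acid, 9 together with the enantiomeric (2S,3S,4E)-acid F2. Classical resolution by crystallizing the 1-phenylethylammonium salt of 9 F3 (using one enantiomer of the amine, chosen by trial so that its salt with 9 crystallizes), then acidification, returns enantiopure 9.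

Step 5 (lactone to cyclic ether beside a free acid and a styrene). Risks are hydride delivery at the benzylic end of the conjugated cation, over-reduction of the lactolate, or reductive opening of the 2-aryl ether. The fallback sets out from 9 and comes back at 12, skipping 11. LiAlH4 (THF, −20 to 0 °C) reduces both the acid and the lactone of 9 to the triol F5. Acid-catalysed cyclodehydration (PPTS cat., CH2Cl2) then ionizes the para-silyloxybenzylic alcohol, and 5-exo capture by the allylic primary OH gives the thermodynamic 2,3-trans tetrahydrofuran 12. The other primary OH could only form an oxetane.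

Step 4 (E1cB opening of one lactone). Risks are that the elimination is stereoelectronically slow because the leaving oxygen sits in a five-membered ring, that a second elimination occurs, or that DBU attacks the silyl ethers. The fallback sets out from 8 and comes back at 10, reversing the order of reduction and elimination. One equivalent of i-Bu2AlH at −78 °C half-reduces 8 to the mono-lactol F4 (unreacted 8 is recycled). Its open hydroxy-aldehyde form is far more acidic than a lactone, so catalytic Et3N triggers β-elimination of the remaining lactone carboxylate. Re-closure of the freed benzylic OH on the resulting E-enal gives lactol 10, which is reduced with Et3SiH and BF3·OEt2 to 11 as in step 5.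

**Further compounds**
F1 | step 3 | (1S,2S,5S,6S)-2,6-di(Ar)-3,7-dioxabicyclo[3.3.0]octane-4,8-dione, the enantiomer of 8 formed with it as the racemate | O=C1[C@@H]2[C@@H](c3ccc(O[Si](C(C)C)(C(C)C)C(C)C)c(OC)c3)OC(=O)[C@@H]2[C@@H](c2ccc(O[Si](C(C)C)(C(C)C)C(C)C)c(OC)c2)O1
F2 | step 3 | (2S,3S,4E)-2-(Ar)-4-[(Ar)methylidene]-5-oxooxolane-3-carboxylic acid, the enantiomer of 9 formed with it as the racemate | OC(=O)[C@@H]1[C@@H](c2ccc(O[Si](C(C)C)(C(C)C)C(C)C)c(OC)c2)OC(=O)/C1=C/c1ccc(O[Si](C(C)C)(C(C)C)C(C)C)c(OC)c1
F3 | step 3 | 1-phenylethylammonium salt of 9; hand of the amine not drawn | CC([NH3+])c1ccccc1.[O-]C(=O)[C@H]1[C@H](c2ccc(O[Si](C(C)C)(C(C)C)C(C)C)c(OC)c2)OC(=O)/C1=C/c1ccc(O[Si](C(C)C)(C(C)C)C(C)C)c(OC)c1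
F4 | step 4 | mono-lactol of 8: (1R,2R,5R,6R)-8-hydroxy-2,6-di(Ar)-3,7-dioxabicyclo[3.3.0]octan-4-one, both C8 anomers | O=C1[C@H]2[C@H](c3ccc(O[Si](C(C)C)(C(C)C)C(C)C)c(OC)c3)OC(O)[C@H]2[C@H](c2ccc(O[Si](C(C)C)(C(C)C)C(C)C)c(OC)c2)O1
F5 | step 5 | (1R,2S,3E)-1-(Ar)-2-(hydroxymethyl)-3-[(Ar)methylidene]butane-1,4-diol | OC[C@H](/C(CO)=C\c1ccc(O[Si](C(C)C)(C(C)C)C(C)C)c(OC)c1)[C@H](c1ccc(O[Si](C(C)C)(C(C)C)C(C)C)c(OC)c1)O
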